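The data are simulated for substances that don't exist; noise was put on by code.

the same everywhere: Q 1.5 M; J 1.5 M; L 0.27 mM

| charge | G | Z | remark |
|---|---|---|---|
| zeta | 0.90 M | 2.1 mM | run made earlier |
| gamma | 0.90 M | 3.3 mM | run made earlier |
| alpha | 1.8 M | 1.5 mM | run made earlier |
| flask | 0.900 M | 1.5 mM |  |

| run | time / h | E / % |
|---|---|---|
| zeta | 4.00 | 20.7 |
| zeta | 8.00 | 21.5 |
| zeta | 20.0 | 19.9 |
| zeta | 50.0 | 20.7 |
| gamma | 4.00 | 20.4 |
| gamma | 8.00 | 19.8 |
| gamma | 20.0 | 20.1 |
| gamma | 50.0 | 20.9 |
| alpha | 12.0 | 38.0 |
| alpha | 25.0 | 36.6 |
| alpha | 40.0 | 37.5 |
| alpha | 50.0 | 37.7 |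

(readings scatter by 0.5 percentage points)

- Z is single-handed; Q and J are mirror images of each other, charged as a racemate, each of them at the stated concentration

* apparent order in Z when 20 % of the Q and J together are converted (percent change of the rate of making E for one percent more Z charged)
* apparent order in G when 20 % of the Q and J together are converted (percent change of the rate of making E for one percent more G charged)

Zeta shows no slowness to measure: E (the product of the enantiomer Q, charged beside its mirror image J) reads 20.7 % after 4.00 h and 20.7 % after 50.0 h. So we turn the settings by hand. More of the catalyst Z should hasten E and leave its end alone, and gamma, with 3.3 mM against 2.1 mM in zeta, ends at 20.9 %. More of the reagent G should raise the end if G is the limiting reagent, and alpha, with 1.8 M of G and 1.5 mM of Z, ends higher than zeta, at 37.7 %.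

The orders asked compare flasks at equal conversion, so we look at the remainder of a charge. With the amount taken held fixed, one percent more charge means λ percent more left, where λ is charge over remainder; a species nothing takes from has λ = 1, the zero of our scale. If each turnover uses one G, 20 % conversion in the flask leaves 0.300 M of 0.900 M, so λ = 3.00, the leverage of G: its charge over what is left of it. In alpha the same conversion gives 1.50. If each L takes one Z and no L remains by that conversion, the leverage of Z in the flask is 1.22. We assume true order one in each, so our reckoned orders equal these leverages.

The forecast gives 1.1 in Z and 2.2 in G: “With true order 0–1, I expect about 2.” Our figure for G is higher.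

The flask gives 1.2 in Z and 3.0 in G.

    G + Z + Q → Z + E (k = 1070 /M²/h)
    G + Z + J → Z + D (k = 445 /M²/h)
    Z + L → X (k = 8390 /M/h)

In the flask, the half-life of G by the step to E was 0.43 h at 0.0103 d, shorter than the 0.91 h by the step to D, the product of J, and at 2.50 d the flask holds G at 0 % of its charge, with E at 20.3 % and D at 9.72 % of the Q and J together charged. At 20 % conversion in the flask the leverage of G stands at 3.00 beside the order 3.0, and the inverse of the leverage of Z, 82.0 %, stands beside the share of the catalyst that is Z, 82.2 %.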